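Divide first. The next flask takes 0.020 M of X, and I have to decide whether E stays at 0.0180 M or goes up.

| setting | south-west | west | north | flask |
|---|---|---|---|---|
| X | 0.020 M | 0.020 M | 0.030 M | 0.020 M |
| E | 0.025 M | 0.040 M | 0.018 M | 0.0180 M |
| remark | run made earlier | run made earlier | run made earlier |  |
| time |  |  |  | 5.0 d |

| south-west: time / d | south-west: J / % | west: time / d | west: J / % | north: time / d | north: J / % |
|---|---|---|---|---|---|
| 0.417 | 0 | 0.625 | 0.8 | 1.25 | 1.9 |
| 0.833 | 1.0 | 1.67 | 48.0 | 2.50 | 30.0 |
| 2.00 | 14.5 | 3.00 | 97.0 | 4.00 | 55.8 |
| 5.00 | 91.5 | 5.00 | 99.6 | 5.00 | 58.5 |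

(scatter of a reading: 0.5 percentage points)

* amount of J in percent of the X charged, at 25 h, 2.5 d and 5.0 d

- a reading or a percentage of J counts all its forms, free or not

The north run slows late, and its last reading of 58.5 % of the X charged is 0.0175 M of J, close to the 0.018 M of E charged there. I read this as X and E going one to one.

Equal charges are then the zero of my scale, the case with neither partner in excess. Below that point E is the limiting reagent, and I carry one quantity: the ceiling, c(E)/c(X), the most J a one-to-one reaction can give in percent of the X charged. For this flask it is 90.0 %.

Reaching it is another matter. The south-west run holds more E than this flask, and it climbs late, from 14.5 % at 2.00 d to 91.5 % at 5.00 d. So I expect this flask to stand below its ceiling at 5.0 d. I leave E as charged and take the readings.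

The forecast gives 0.7 %, 8.5 % and 60 %, and it reads the north run as I do: “so X and E react 1:1, and the flask's ceiling is 90%”.

The flask gives 0.476 %, 9.07 % and 65.4 %. The forecast is higher at the first time and lower at the last.

    X + E + G → J + 2 G (k = 240 /M²/h)
    X + E → J + G (k = 0.00300 /M/h)
    L ⇌ J, rate k3*(cs3 - [J]) while solid is left; crystals form when [J] > cs3 (solubility = 10.0 mM, k = 1.00 /h)

At 5.0 d the flask stands 25 percentage points under its ceiling, with 27 % of its E left. The using up of E and the time allowed act together here. With the using up of E taken away, the same flask gives 95.2 % at 5.0 d. With the limit of time taken away, the flask left to 50.0 d gives 90.0 %, its ceiling, with E at 0 %. The same division gives the north run a ceiling of 60.0 %, and its reading at 5.00 d is 58.5 %.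

The readings stem from a simulated flask for an exercise.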